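**Assumption:** the SMILES is read as the (1S,2S,5R,6R) isomer of 2,6-bis(3,4-dimethoxyphenyl)-3,7-dioxabicyclo[3.3.0]octan-1-ol (C1 = carbinol bridgehead, C2 = ArCH on C1, O3, C4, C5 = CH bridgehead, C6 = ArCH on C5, O7, C8). In this isomer both aryl groups sit on the concave (endo) face.

## Structural features

The target is a furofuran lignan: two tetrahydrofuran rings, ring A (C1, C5, C6, O7, C8) and ring B (C1, C2, O3, C4, C5), cis-fused through the C1–C5 bond. C1 is a fully substituted carbinol carbon at the ring fusion, C5 is the CH bridgehead, and C2 and C6 each carry a 3,4-dimethoxyphenyl group and a ring oxygen. The four stereocentres C2–C1–C5–C6 are contiguous. Read in three dimensions, H2, the C1 hydroxyl, H5 and H6 all lie on the convex face, so both aryl groups are endo, which is the arrangement disfavoured at equilibrium. The two electron-rich benzylic ether bonds (C2–O3 and C6–O7) are fragile: acid ionizes them and they re-close to the exo epimers. The real difficulty is to place both aryl groups on the concave face, next to a bridgehead tertiary alcohol, without exposing a finished benzylic centre to acid. The key step exploits the fact that the O–C1 and H–C2 bonds are cis on ring B and both on the open convex face, so one syn addition to a C1=C2 enol ether can make both.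

## Logic of the disconnections

**19 ⇒ 17.** Bonds cut: C1–OH and C2–H (retro syn hydration across C1–C2). These bonds are cis and convex, so one syn addition makes both. The cut removes two stereocentres, the tertiary alcohol and the acid-sensitive C2 centre, and leaves a planar tetrasubstituted enol ether. The forward step must put boron on C1 and not C2, add only on the face of H5, and use no acid. In one sentence, the route is a convex-face syn hydroboration–oxidation of 17.

**17 ⇒ 15 ⇒ 13 + 9.** The C1=C2 π bond is traced back to a C2–OH/C1–H pair in 15, and the C2–aryl bond is then cut to the lactone carbonyl of 13 and the arylmagnesium reagent 14 made from 9. C2 has no stereochemistry at this stage, and H1 is the only β-hydrogen, so 17 is the only enol ether that can form. The forward steps need mono-addition to the lactone by a nucleophile of low basicity, and a dehydration mild enough not to ionize C6–O7.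

**13 ⇒ 11 ⇒ 8 + 9.** Bonds cut: C6–H, then C6–aryl. Because 8 is C2-symmetric, its two carbonyl groups are homotopic and the first aryl group can enter at either one. The C6–H bond is then made by hydride delivery to the ring A oxocarbenium ion 12 on the convex face, which places the aryl group endo. The forward steps need a single addition of 10 and a reduction under kinetic control.

**8 ⇒ 7 ⇒ 6.** Bonds cut: the two lactone C–O bonds, O3–C2 and O7–C6. Each hydroxymethyl group can reach only the distal acyl group through a five-membered ring, so the (R,R) chain of 7 folds to the cis-fused bicycle and releases the auxiliary. Only the like (R,R) isomer can do this.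

**6 ⇒ 4 + 4.** Bond cut: the central C1–C5 bond, between two α-carbons of like (nucleophilic) polarity. Forward, this is an oxidative coupling of the enolate 5. The hidden symmetry about this bond halves the problem, and the auxiliary controls both centres in the same sense. The forward step needs single-electron oxidation to outrun β-elimination of benzyloxide, and like selectivity.

**4 ⇒ 1 + 2 (via 3).** Bond cut: the imide N–C(O) bond, a routine acylation that joins the three-carbon acid to the auxiliary.

## Other disconnections considered

**Alternative 1:** (the first that comes to mind) Cut C2–H and C6–H, with both aryl–carbon bonds, symmetrically. The enolate of 8 would be hydroxylated at the bridgehead to the hydroxy dilactone A1, two equivalents of 10 would add to give the bis-hemiketal A2, and a double ionic hydrogenation (Et3SiH, BF3·OEt2) would be the key step. This sequence would be two steps shorter than the chosen route. The objection is that the second C–H bond is made by a Lewis acid in the presence of the electron-rich endo benzylic ether formed first, which should ionize and drift to the exo epimer. The C2 oxocarbenium ion would also sit next to a free tertiary hydroxyl, which invites neighbouring-group capture or a semipinacol shift and weakens the facial bias. The chosen plan makes the C1–O and C2–H bonds in one acid-free syn addition whose relative configuration is fixed by geometry.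

**Alternative 2:** Cut C1–C2 by a Norrish–Yang photocyclization of the ring A ketone A3. The excited carbonyl abstracts a benzylic ether hydrogen (1,6-shift), and radical recombination closes ring B and creates the C1 carbinol in one step. The idea is attractive, but A3 needs a 4,5-cis arrangement at a centre α to the ketone, which should epimerize to trans. The recombination should also place the aryl group on the convex face (cis to OH), the wrong C2 epimer here, and α-cleavage toward C8 competes.

**Alternative 3:** Cut C1–C2 by C–H insertion. The carbenoid from the diazo lactone A4 (Rh2(OAc)4, dirhodium tetraacetate) would insert into the benzylic ether C–H to give the bicyclic lactone A5, with a kinetic preference for the endo aryl group. C1 is made as C–H, so bridgehead hydroxylation, lactone reduction and ring A etherification would still follow. A4 also needs a cis-4,5-disubstituted lactone and a diazo transfer, and the carbenoid can attack the electron-rich arene or the ether oxygen. The endo outcome is a transition-state preference, not a geometric necessity, and the route is longer.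

Key step: step 8

## Steps

**Step 1**
Reactants: 1 3-(benzyloxy)propanoic acid; 2 (R)-4-benzyl-1,3-oxazolidin-2-one
Product: 4 (R)-4-benzyl-3-[3-(benzyloxy)propanoyl]-1,3-oxazolidin-2-one, via mixed pivalic anhydride 3 (not isolated)
Conditions: PivCl, Et3N, THF, −20 °C; then 2, LiCl, −20 °C → rt
Reagents that add atoms: none
Why: N-acylation of the oxazolidinone through the mixed anhydride; the hindered pivaloyl carbonyl is not attacked, so only the 3-(benzyloxy)propanoyl group is transferred.

**Step 2**
Reactants: 4 (two molecules)
Product: 6 (2R,3R)-1,4-bis[(R)-4-benzyl-2-oxo-1,3-oxazolidin-3-yl]-2,3-bis[(benzyloxy)methyl]butane-1,4-dione, via lithium Z-enolate 5 (not isolated)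
Conditions: LiN(i-Pr)2, THF, −78 °C; then CuCl2 (1.1 equiv), DMF/THF, −78 → −20 °C
Reagents that add atoms: none
Why: Oxidative enolate homocoupling: divalent copper oxidizes the chelated Z-enolate by one electron and the α-carbons of two units join. Each unit should react on the face away from the auxiliary benzyl group, as in alkylations of this auxiliary, so both new centres have the same sense and the like (R,R) dimer is expected from the (R)-auxiliary.

**Step 3**
Reactants: 6
Product: 8 (1R,5R)-3,7-dioxabicyclo[3.3.0]octane-2,6-dione, via diol bis-imide 7 (not isolated)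
Conditions: H2 (1 atm), Pd(OH)2/C, EtOAc, rt; filter; then Et3N (cat.), CH2Cl2, rt
Reagents that add atoms: none
Why: Hydrogenolysis frees both primary alcohols, and each attacks the distal activated imide carbonyl (γ-lactonization) with loss of the auxiliary. The (R,R) configuration from step 2 is carried over unchanged and fixes the cis ring fusion.

**Step 4**
Reactants: 8; 9 4-bromo-1,2-dimethoxybenzene
Product: 11 (1R,5R)-6-(3,4-dimethoxyphenyl)-6-hydroxy-3,7-dioxabicyclo[3.3.0]octan-2-one (C6 epimers), via (3,4-dimethoxyphenyl)lithium 10 (not isolated)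
Conditions: 9, n-BuLi, THF, −78 °C; cannulate into 8 (1.3 equiv), THF, −78 °C; sat. aq NH4Cl
Reagents that add atoms: none
Why: Bromine–lithium exchange, then 1,2-addition of the aryllithium to one of the two homotopic lactone carbonyls. The tetrahedral lithium alkoxide is stable at −78 °C, which should stop the reaction at the hemiketal.

**Step 5**
Reactants: 11
Product: 13 (1R,5R,6R)-6-(3,4-dimethoxyphenyl)-3,7-dioxabicyclo[3.3.0]octan-2-one (aryl endo), via oxocarbenium ion 12 (not isolated)
Conditions: Et3SiH, BF3·OEt2, CH2Cl2, −78 → −40 °C; sat. aq NaHCO3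
Reagents that add atoms: none
Why: Ionic hydrogenation of the hemiketal. Hydride should reach C6 of the ring A oxocarbenium ion from the convex face (cis to H5), which sets H6 exo and the aryl group endo under kinetic control. The lactone is inert, and C1/C5 anchor the cis fusion.

**Step 6**
Reactants: 13; 9 4-bromo-1,2-dimethoxybenzene
Product: 15 (1R,5R,6R)-2,6-bis(3,4-dimethoxyphenyl)-3,7-dioxabicyclo[3.3.0]octan-2-ol (C2 epimers), via (3,4-dimethoxyphenyl)magnesium bromide 14 (not isolated)
Conditions: 9, Mg turnings, I2 (cat.), THF, 40 °C → rt; then add to 13 (1.05 equiv of the reagent), THF, −78 → −20 °C; sat. aq NH4Cl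
Reagents that add atoms: none
Why: Magnesium insertion into the aryl bromide gives the Grignard reagent, and its 1,2-addition to the remaining lactone (Grignard addition) gives the cyclic hemiketal after the mild quench. The magnesium reagent is less basic than the lithium reagent, which matters because 13 is the limiting component and carries the enolizable H1. The new C2 centre need not be controlled because it becomes sp2 in the next step.

**Step 7**
Reactants: 15
Product: 17 (5R,6R)-2,6-bis(3,4-dimethoxyphenyl)-3,7-dioxabicyclo[3.3.0]oct-1-ene, via hemiketal methanesulfonate 16 (not isolated)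
Conditions: MsCl, Et3N (excess), DMAP (cat.), CH2Cl2, −20 °C → rt; Et3N-buffered work-up
Reagents that add atoms: none
Why: Sulfonylation of the hemiketal hydroxyl, ionization to the aryl-stabilized oxocarbenium ion, and loss of H1, the only β-hydrogen, give the tetrasubstituted enol ether. The medium stays basic, so C6–O7 is not ionized, and C5 and C6 are untouched.

**Step 8**
Reactants: 17
Product: 19 (1S,2S,5R,6R)-2,6-bis(3,4-dimethoxyphenyl)-3,7-dioxabicyclo[3.3.0]octan-1-ol (target), via tertiary alkylborane 18 (not isolated)
Conditions: BH3·THF (3 equiv), THF, 0 °C → rt; then aq NaOH, 30% H2O2, 0 °C → rt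
Reagents that add atoms: hydrogen peroxide, OO
Why: BH3 adds across C1=C2 through the four-centre transition state, boron to C1 (β to O3) and hydride to C2, which carries the partial positive charge stabilized by O3 and the dimethoxyphenyl ring; alkaline peroxide then replaces boron by OH with retention through the 1,2-shift from boron to oxygen. The closest known reaction type is hydroboration–oxidation of cyclic enol ethers such as 1-aryl glycals and 2,3-dihydrofurans, which gives trans-2-aryl-3-hydroxy cyclic ethers. The step closes no ring; both rings are in place and only the planar C1=C2 unit becomes two stereocentres. C1 is controlled by the bicycle: boron must enter on the convex face, cis to H5, because addition on the other face would lead to a trans-fused bicyclo[3.3.0] skeleton and that face is also roofed by the endo aryl group on C6. C2 is controlled by the syn mode of addition: H2 arrives on the same face as boron, so the aryl group is pushed to the concave face, trans to the new hydroxyl. The step needs regioselectivity (boron at C1), convex-face selectivity, and survival of the β-alkoxyborane 18 until oxidation; the enol ether polarization, the cup shape of 17, and low temperature with prompt oxidation should secure these. Benzylic and aryl methyl ethers are inert to BH3 and to alkaline peroxide, so the finished endo centres never meet acid.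

## Compound list

1 | 3-(benzyloxy)propanoic acid | OC(=O)CCOCc1ccccc1 | starting material
2 | (R)-4-benzyl-1,3-oxazolidin-2-one | O=C1N[C@H](Cc2ccccc2)CO1 | starting material
3 | 3-(benzyloxy)propanoic pivalic anhydride | CC(C)(C)C(=O)OC(=O)CCOCc1ccccc1 | intermediate
4 | (R)-4-benzyl-3-[3-(benzyloxy)propanoyl]-1,3-oxazolidin-2-one | O=C(CCOCc1ccccc1)N1[C@H](Cc2ccccc2)COC1=O | intermediate
5 | lithium (Z)-enolate of 4 | [Li+].[O-]/C(=C\COCc1ccccc1)N1[C@H](Cc2ccccc2)COC1=O | intermediate
6 | (2R,3R)-1,4-bis[(R)-4-benzyl-2-oxo-1,3-oxazolidin-3-yl]-2,3-bis[(benzyloxy)methyl]butane-1,4-dione | O=C(N1[C@H](Cc2ccccc2)COC1=O)[C@@H](COCc1ccccc1)[C@H](COCc1ccccc1)C(=O)N1[C@H](Cc2ccccc2)COC1=O | intermediate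
7 | (2R,3R)-1,4-bis[(R)-4-benzyl-2-oxo-1,3-oxazolidin-3-yl]-2,3-bis(hydroxymethyl)butane-1,4-dione | O=C(N1[C@H](Cc2ccccc2)COC1=O)[C@@H](CO)[C@H](CO)C(=O)N1[C@H](Cc2ccccc2)COC1=O | intermediate
8 | (1R,5R)-3,7-dioxabicyclo[3.3.0]octane-2,6-dione (cis-fused, C2-symmetric) | O=C1OC[C@H]2[C@@H]1COC2=O | intermediate
9 | 4-bromo-1,2-dimethoxybenzene | COc1ccc(Br)cc1OC | starting material
10 | (3,4-dimethoxyphenyl)lithium | [Li]c1ccc(OC)c(OC)c1 | intermediate
11 | (1R,5R)-6-(3,4-dimethoxyphenyl)-6-hydroxy-3,7-dioxabicyclo[3.3.0]octan-2-one (C6 epimers) | COc1ccc(cc1OC)C1(O)OC[C@H]2[C@@H]1COC2=O | intermediate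
12 | (1R,5R)-6-(3,4-dimethoxyphenyl)-2-oxo-3,7-dioxabicyclo[3.3.0]oct-6-en-7-ium hydroxytrifluoroborate | COc1ccc(cc1OC)C1=[O+]C[C@H]2[C@@H]1COC2=O.O[B-](F)(F)F | intermediate
13 | (1R,5R,6R)-6-(3,4-dimethoxyphenyl)-3,7-dioxabicyclo[3.3.0]octan-2-one (aryl endo, H6 cis to H5) | COc1ccc([C@@H]2OC[C@H]3[C@@H]2COC3=O)cc1OC | intermediate
14 | (3,4-dimethoxyphenyl)magnesium bromide | Br[Mg]c1ccc(OC)c(OC)c1 | intermediate
15 | (1R,5R,6R)-2,6-bis(3,4-dimethoxyphenyl)-3,7-dioxabicyclo[3.3.0]octan-2-ol (C2 epimers) | COc1ccc([C@@H]2OC[C@H]3[C@@H]2COC3(O)c2ccc(OC)c(OC)c2)cc1OC | intermediate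
16 | (1R,5R,6R)-2,6-bis(3,4-dimethoxyphenyl)-3,7-dioxabicyclo[3.3.0]octan-2-yl methanesulfonate | COc1ccc([C@@H]2OC[C@H]3[C@@H]2COC3(OS(C)(=O)=O)c2ccc(OC)c(OC)c2)cc1OC | intermediate
17 | (5R,6R)-2,6-bis(3,4-dimethoxyphenyl)-3,7-dioxabicyclo[3.3.0]oct-1-ene (6-aryl endo) | COc1ccc([C@@H]2OCC3=C(c4ccc(OC)c(OC)c4)OC[C@H]23)cc1OC | intermediate
18 | [(1R,2R,5R,6R)-2,6-bis(3,4-dimethoxyphenyl)-3,7-dioxabicyclo[3.3.0]octan-1-yl]borane (boron on the convex face) | COc1ccc([C@@H]2OC[C@@]3(B)[C@@H]2CO[C@H]3c2ccc(OC)c(OC)c2)cc1OC | intermediate
19 | (1S,2S,5R,6R)-2,6-bis(3,4-dimethoxyphenyl)-3,7-dioxabicyclo[3.3.0]octan-1-ol (both aryl groups endo) | COc1ccc([C@@H]2OC[C@@]3(O)[C@@H]2CO[C@H]3c2ccc(OC)c(OC)c2)cc1OC | target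

## Step count and least certain steps

Total: 8 steps. Longest linear sequence: 8 steps (1 and 2 to 19; 9 enters twice).

**Step 8 (key step).** The β-alkoxyborane may undergo ring-opening elimination across C1–C2, or addition to the hindered tetrasubstituted double bond may be slow enough that the enol ether is simply hydrated on work-up. Fallback, from 17: catalytic OsO4 with N-methylmorpholine N-oxide should dihydroxylate the enol ether on the convex face to give (1S,5R,6R)-2,6-bis(3,4-dimethoxyphenyl)-3,7-dioxabicyclo[3.3.0]octane-1,2-diol F1. Ionic hydrogenation of this hemiketal (Et3SiH, BF3·OEt2, CH2Cl2, −78 °C), with hydride delivered to C2 on the convex face, returns to the route at 19.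

**Step 2.** The radical coupling may be unselective (like/unlike mixture), and benzyloxide may be lost from the enolate by β-elimination before oxidation. Fallback, from 4: the sodium enolate (NaN(SiMe3)2, THF, −78 °C) is alkylated in a two-electron SN2 reaction, with inversion, by the serine-derived triflate benzyl (S)-3-(benzyloxy)-2-{[(trifluoromethyl)sulfonyl]oxy}propanoate F2. This gives the imide ester benzyl (2R,3R)-4-[(R)-4-benzyl-2-oxo-1,3-oxazolidin-3-yl]-2,3-bis[(benzyloxy)methyl]-4-oxobutanoate F3. Hydrogenolysis of its three benzyl groups gives the dihydroxy acid (2R,3R)-4-[(R)-4-benzyl-2-oxo-1,3-oxazolidin-3-yl]-2,3-bis(hydroxymethyl)-4-oxobutanoic acid F4, and acid-catalysed double lactonization (TsOH, toluene) returns to the route at 8.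

**Step 4.** A second addition of the aryllithium (to the other lactone or to the ring-opened ketone) or enolization of 8 may erode the mono-adduct. Fallback, from 8: aminolysis of one of the two homotopic lactones with MeNH(OMe)·HCl and AlMe3 gives the N-methoxy-N-methylamide (3R,4R)-4-(hydroxymethyl)-N-methoxy-N-methyl-5-oxooxolane-3-carboxamide F5. Two equivalents of 10 are then expected to react at the amide and stop at the chelated adduct, and work-up releases the ketone, closes the hemiketal and returns to the route at 11.

**Step 5.** The new endo benzylic ether may ionize under BF3 and re-close to the exo epimer, or hydride delivery may not be fully convex-face selective. Fallback, from 11: the open hydroxy-ketone tautomer is reduced under reagent control (2-methyl-CBS-oxazaborolidine of the handedness that delivers F6, BH3·SMe2) to the (R)-carbinol, the diol (3R,4R)-4-[(R)-(3,4-dimethoxyphenyl)(hydroxy)methyl]-3-(hydroxymethyl)oxolan-2-one F6. Mitsunobu cyclodehydration (PPh3, DIAD) activates the primary hydroxyl, so the benzylic oxygen closes ring A by SN2 at C8 with C6 untouched; this returns to the route at 13.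

**Step 6.** The magnesium alkoxide of the first adduct may open to the aryl ketone while the Grignard reagent is still present, so that a second aryl group adds and a diaryl carbinol results. Fallback, from 13: aminolysis of the lactone with MeNH(OMe)·HCl and AlMe3 gives the N-methoxy-N-methylamide (3R,4R,5R)-5-(3,4-dimethoxyphenyl)-4-(hydroxymethyl)-N-methoxy-N-methyloxolane-3-carboxamide F7. Two equivalents of 14 (the first is spent on the hydroxyl) then stop at the chelated tetrahedral adduct, and work-up releases the ketone, which closes to the hemiketal and returns to the route at 15.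

**Step 7.** The open-chain tautomer of 15 may be sulfonylated at its primary hydroxyl and then cyclize through carbon to a cyclopropyl ketone, or the acid-labile enol ether may rehydrate on isolation. Fallback, from 13: KN(SiMe3)2 and (PhO)2P(O)Cl give the ketene acetal phosphate (5R,6R)-6-(3,4-dimethoxyphenyl)-3,7-dioxabicyclo[3.3.0]oct-1-en-2-yl diphenyl phosphate F8. Suzuki–Miyaura coupling with (3,4-dimethoxyphenyl)boronic acid (Pd(PPh3)4, aq Na2CO3, THF) then returns to the route at 17 without passing through a hemiketal.

## Further compounds

F1 | step 8 | (1S,5R,6R)-2,6-bis(3,4-dimethoxyphenyl)-3,7-dioxabicyclo[3.3.0]octane-1,2-diol (C2 epimers) | COc1ccc([C@@H]2OC[C@@]3(O)[C@@H]2COC3(O)c2ccc(OC)c(OC)c2)cc1OC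
F2 | step 2 | benzyl (S)-3-(benzyloxy)-2-{[(trifluoromethyl)sulfonyl]oxy}propanoate | O=C(OCc1ccccc1)[C@H](COCc1ccccc1)OS(=O)(=O)C(F)(F)F
F3 | step 2 | benzyl (2R,3R)-4-[(R)-4-benzyl-2-oxo-1,3-oxazolidin-3-yl]-2,3-bis[(benzyloxy)methyl]-4-oxobutanoate | O=C(N1[C@H](Cc2ccccc2)COC1=O)[C@@H](COCc1ccccc1)[C@H](COCc1ccccc1)C(=O)OCc1ccccc1
F4 | step 2 | (2R,3R)-4-[(R)-4-benzyl-2-oxo-1,3-oxazolidin-3-yl]-2,3-bis(hydroxymethyl)-4-oxobutanoic acid | O=C(N1[C@H](Cc2ccccc2)COC1=O)[C@@H](CO)[C@H](CO)C(O)=O
F5 | step 4 | (3R,4R)-4-(hydroxymethyl)-N-methoxy-N-methyl-5-oxooxolane-3-carboxamide | CON(C)C(=O)[C@H]1COC(=O)[C@H]1CO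
F6 | step 5 | (3R,4R)-4-[(R)-(3,4-dimethoxyphenyl)(hydroxy)methyl]-3-(hydroxymethyl)oxolan-2-one | COc1ccc([C@H](O)[C@H]2COC(=O)[C@H]2CO)cc1OC
F7 | step 6 | (3R,4R,5R)-5-(3,4-dimethoxyphenyl)-4-(hydroxymethyl)-N-methoxy-N-methyloxolane-3-carboxamide | COc1ccc([C@@H]2OC[C@H](C(=O)N(C)OC)[C@@H]2CO)cc1OC
F8 | step 7 | (5R,6R)-6-(3,4-dimethoxyphenyl)-3,7-dioxabicyclo[3.3.0]oct-1-en-2-yl diphenyl phosphate | COc1ccc([C@@H]2OCC3=C(OP(=O)(Oc4ccccc4)Oc4ccccc4)OC[C@H]23)cc1OC
A1 | alternative 1 | (1S,5S)-1-hydroxy-3,7-dioxabicyclo[3.3.0]octane-2,6-dione | O=C1OC[C@@]2(O)[C@@H]1COC2=O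
A2 | alternative 1 | (1S,5S)-2,6-bis(3,4-dimethoxyphenyl)-3,7-dioxabicyclo[3.3.0]octane-1,2,6-triol (C2 and C6 epimers) | COc1ccc(cc1OC)C1(O)OC[C@@]2(O)[C@@H]1COC2(O)c1ccc(OC)c(OC)c1
A3 | alternative 2 | (4R,5R)-5-(3,4-dimethoxyphenyl)-4-{[(3,4-dimethoxyphenyl)methoxy]methyl}oxolan-3-one | O=C1CO[C@@H](c2ccc(OC)c(OC)c2)[C@H]1COCc1ccc(OC)c(OC)c1
A4 | alternative 3 | (4R,5R)-3-diazo-5-(3,4-dimethoxyphenyl)-4-{[(3,4-dimethoxyphenyl)methoxy]methyl}oxolan-2-one | O=C1O[C@@H](c2ccc(OC)c(OC)c2)[C@@H](COCc2ccc(OC)c(OC)c2)C1=[N+]=[N-]
A5 | alternative 3 | (1S,2R,5R,6R)-2,6-bis(3,4-dimethoxyphenyl)-3,7-dioxabicyclo[3.3.0]octan-8-one (both aryl groups endo) | COc1ccc([C@@H]2OC(=O)[C@H]3[C@@H]2CO[C@H]3c2ccc(OC)c(OC)c2)cc1OC
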